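## Retrosynthetic overview

1. Target 33 comes from ester 30 by desilylation, oxidation and tert-butyl ester cleavage; 30 is made by a late Yamaguchi union of hydrindenone alcohol 21 (C15 core) with (2E,4E,6R)-dienoic acid 28 (C10 acyl part).
2. 21 comes from bicyclic enone 14 by α′-alkylation with allylic bromide 17 and then γ-hydroxylation (vinylogous Rubottom).
3. 14 comes from 1,4-diketone 12 by aldol condensation (five-membered ring closed second); 12 comes from aldehyde 7 by a two-carbon extension.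
4. The six-membered ring is formed first: a catalytic asymmetric Diels–Alder reaction of silyloxydiene 2 with formyl ester 5 sets C7 and C7a.
5. 28 comes from (R)-2-methylbutanal by two Wittig olefinations; the stereocentre comes from asymmetric hydrogenation of tiglic acid.

Assumption: the S-configured oxazaborolidinium catalyst is taken to expose the Re face at C-alpha of enal 5, as it does for 2-methylacrolein; if the opposite sense were found, the R-catalyst would be used.

Ring atoms of the bicyclic compounds are numbered as in 1H-indene (C1, C2, C3, C3a, C4–C7, C7a).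

## Route

Step 1
Reactants: 1 (2E)-but-2-enal (crotonaldehyde)
Product: 2 [(1E)-buta-1,3-dien-1-yloxy]tri(propan-2-yl)silane
Conditions: iPr3SiOTf, Et3N, Et2O, 0 °C → rt
Reagents that add atoms: triisopropylsilyl trifluoromethanesulfonate, CC(C)[Si](OS(=O)(=O)C(F)(F)F)(C(C)C)C(C)C
Why: Soft γ-enolisation of the enal and O-silylation of the dienolate give the (E)-dienol silyl ether; no stereocentre is formed.

Step 2
Reactants: 3 3-methylbut-2-enoic acid
Product: 4 tert-butyl 3-methylbut-2-enoate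
Conditions: 2-methylpropene (excess), H2SO4 (cat.), CH2Cl2, sealed vessel, rt
Reagents that add atoms: 2-methylpropene, CC(C)=C
Why: Acid-catalysed addition of the carboxylic acid to isobutene (tert-butyl cation capture) installs an ester that resists bases and nucleophiles and is removed by acid at the end.

Step 3
Reactants: 4 tert-butyl 3-methylbut-2-enoate
Product: 5 tert-butyl (2E)-3-methyl-4-oxobut-2-enoate
Conditions: SeO2 (1.2 equiv), 1,4-dioxane, 100 °C
Reagents that add atoms: selenium dioxide, O=[Se]=O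
Why: Riley allylic oxidation (ene reaction, then [2,3]-shift) attacks the methyl group trans to the ester and gives the (E)-enal.

Step 4
Reactants: 2 [(1E)-buta-1,3-dien-1-yloxy]tri(propan-2-yl)silane; 5 tert-butyl (2E)-3-methyl-4-oxobut-2-enoate
Product: 6 tert-butyl (1R,5R,6S)-6-formyl-6-methyl-5-[(triisopropylsilyl)oxy]cyclohex-3-ene-1-carboxylate
Conditions: 2 (2 equiv), (S)-3,3-diphenyl-1-(2-methylphenyl)tetrahydro-1H,3H-pyrrolo[1,2-c][1,3,2]oxazaborole (20 mol%), HN(SO2CF3)2 (18 mol%), CH2Cl2, −78 °C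
Reagents that add atoms: none
Why: In this oxazaborolidinium-catalysed asymmetric Diels–Alder reaction the boron-bound formyl group steers the silyloxy terminus of the diene onto the methyl-bearing carbon, the E geometry of 5 becomes the cis methyl/ester relationship, attack on the exposed Re face at C-alpha gives (1R,6S), and endo approach of the formyl group gives 5R (a centre that is oxidised later).

Step 5
Reactants: 6 tert-butyl (1R,5R,6S)-6-formyl-6-methyl-5-[(triisopropylsilyl)oxy]cyclohex-3-ene-1-carboxylate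
Product: 7 tert-butyl (1R,2S,3R)-2-formyl-2-methyl-3-[(triisopropylsilyl)oxy]cyclohexane-1-carboxylate
Conditions: H2 (1 atm), 5% Pd/C, EtOAc, rt
Reagents that add atoms: none
Why: Heterogeneous hydrogenation saturates the only C=C bond while the hindered aldehyde, the ester and the silyl ether are left alone; no stereocentre is formed.

Step 6
Reactants: 7 tert-butyl (1R,2S,3R)-2-formyl-2-methyl-3-[(triisopropylsilyl)oxy]cyclohexane-1-carboxylate
Product: 8 tert-butyl (1R,2S,3R)-2-methyl-2-[(1Z)-prop-1-en-1-yl]-3-[(triisopropylsilyl)oxy]cyclohexane-1-carboxylate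
Conditions: EtPPh3Br, KN(SiMe3)2, THF, 0 °C; then 7, −78 °C → rt
Reagents that add atoms: ethyltriphenylphosphonium bromide, CC[P+](c1ccccc1)(c1ccccc1)c1ccccc1.[Br-]
Why: A Wittig olefination with a non-stabilised ylide tolerates the non-enolisable neopentyl aldehyde and gives mainly the Z alkene, whose geometry is irrelevant.

Step 7
Reactants: 8 tert-butyl (1R,2S,3R)-2-methyl-2-[(1Z)-prop-1-en-1-yl]-3-[(triisopropylsilyl)oxy]cyclohexane-1-carboxylate
Product: 10 tert-butyl (1R,2S,3R)-2-(2-hydroxypropyl)-2-methyl-3-[(triisopropylsilyl)oxy]cyclohexane-1-carboxylate (both carbinol epimers), via secondary alkylborane 9 (not isolated)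
Conditions: 9-borabicyclo[3.3.1]nonane, THF, 60 °C; then NaOH, H2O2, H2O, 0 °C → rt
Reagents that add atoms: hydrogen peroxide, OO (the new oxygen); 9-borabicyclo[3.3.1]nonane, B1C2CCCC1CCC2 (held only in 9)
Why: In this hydroboration–oxidation the bulky borane places boron on the alkene carbon remote from the quaternary centre and oxidation with retention gives the secondary alcohol, whose configuration does not matter because it is oxidised in step 9.

Step 8
Reactants: 10 tert-butyl (1R,2S,3R)-2-(2-hydroxypropyl)-2-methyl-3-[(triisopropylsilyl)oxy]cyclohexane-1-carboxylate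
Product: 11 tert-butyl (1R,2S,3R)-3-hydroxy-2-(2-hydroxypropyl)-2-methylcyclohexane-1-carboxylate
Conditions: HF·pyridine, THF, rt → 40 °C
Reagents that add atoms: none
Why: Fluoride-driven Si–O cleavage (strong Si–F bond) frees the hindered secondary alcohol without touching the tert-butyl ester.

Step 9
Reactants: 11 tert-butyl (1R,2S,3R)-3-hydroxy-2-(2-hydroxypropyl)-2-methylcyclohexane-1-carboxylate
Product: 12 tert-butyl (1R,2S)-2-methyl-3-oxo-2-(2-oxopropyl)cyclohexane-1-carboxylate
Conditions: Dess–Martin periodinane (2.4 equiv), CH2Cl2, rt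
Reagents that add atoms: none
Why: Dess–Martin oxidation converts both secondary alcohols into ketones under neutral conditions, which removes the two stereocentres that were never meant to stay and avoids retro-aldol or epimerisation.

Step 10
Reactants: 12 tert-butyl (1R,2S)-2-methyl-3-oxo-2-(2-oxopropyl)cyclohexane-1-carboxylate
Product: 14 tert-butyl (7R,7aS)-7a-methyl-2-oxo-2,4,5,6,7,7a-hexahydro-1H-indene-7-carboxylate, via aldol adduct 13 (not isolated)
Conditions: KOtBu (0.3 equiv), t-BuOH/THF, rt → 50 °C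
Reagents that add atoms: none
Why: Intramolecular aldol condensation (aldol addition of the methyl-ketone enolate to the ring ketone, then E1cB dehydration) closes the cyclopentenone, while the far less acidic C7–H of the hindered tert-butyl ester is not touched and the ester resists Claisen attack.

Step 11
Reactants: 15 2-methylidenepropane-1,3-diol
Product: 16 2-({[tert-butyl(dimethyl)silyl]oxy}methyl)prop-2-en-1-ol
Conditions: 15 (3 equiv), tBuMe2SiCl (1 equiv), imidazole (1.1 equiv), DMF, 0 °C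
Reagents that add atoms: tert-butyl(chloro)dimethylsilane, CC(C)(C)[Si](C)(C)Cl
Why: Statistical mono-silylation of the symmetrical diol (diol in excess) protects one primary alcohol.

Step 12
Reactants: 16 2-({[tert-butyl(dimethyl)silyl]oxy}methyl)prop-2-en-1-ol
Product: 17 {[2-(bromomethyl)prop-2-en-1-yl]oxy}(tert-butyl)dimethylsilane
Conditions: CBr4, PPh3, CH2Cl2, 0 °C
Reagents that add atoms: tetrabromomethane, BrC(Br)(Br)Br
Why: The Appel reaction (alkoxyphosphonium ion displaced by bromide) turns the primary allylic alcohol into the bromide under neutral conditions.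

Step 13
Reactants: 14 tert-butyl (7R,7aS)-7a-methyl-2-oxo-2,4,5,6,7,7a-hexahydro-1H-indene-7-carboxylate; 17 {[2-(bromomethyl)prop-2-en-1-yl]oxy}(tert-butyl)dimethylsilane
Product: 19 tert-butyl (1R,7R,7aS)-1-[2-({[tert-butyl(dimethyl)silyl]oxy}methyl)prop-2-en-1-yl]-7a-methyl-2-oxo-2,4,5,6,7,7a-hexahydro-1H-indene-7-carboxylate, via lithium dienolate 18 (not isolated)
Conditions: LiN(iPr)2 (1.05 equiv), THF, −78 °C; then 17 (1.3 equiv), DMPU, −78 → −40 °C
Reagents that add atoms: lithium diisopropylamide, CC(C)[N-]C(C)C.[Li+] (lithium held only in 18)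
Why: Kinetic α′-deprotonation gives the cross-conjugated enolate, which is alkylated at C1 by the allylic bromide from the face away from the C7 ring branch that carries the ester, that is syn to the angular methyl group, giving 1R, which is also expected to be the more stable C1 epimer.

Step 14
Reactants: 19 tert-butyl (1R,7R,7aS)-1-[2-({[tert-butyl(dimethyl)silyl]oxy}methyl)prop-2-en-1-yl]-7a-methyl-2-oxo-2,4,5,6,7,7a-hexahydro-1H-indene-7-carboxylate
Product: 21 tert-butyl (1R,4S,7R,7aS)-1-[2-({[tert-butyl(dimethyl)silyl]oxy}methyl)prop-2-en-1-yl]-4-hydroxy-7a-methyl-2-oxo-2,4,5,6,7,7a-hexahydro-1H-indene-7-carboxylate, via trimethylsilyl dienol ether 20 (not isolated)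
Conditions: Me3SiOTf, Et3N, CH2Cl2, 0 °C; then mCPBA (1.05 equiv), CH2Cl2, −20 °C; then 10% aq. citric acid, THF, 0 °C
Reagents that add atoms: 3-chloroperoxybenzoic acid, O=C(OO)c1cccc(Cl)c1 (the new oxygen); trimethylsilyl trifluoromethanesulfonate, C[Si](C)(C)OS(=O)(=O)C(F)(F)F (silicon held only in 20)
Why: In this vinylogous Rubottom oxidation soft enolisation removes the accessible γ-hydrogen at C4 in preference to the hindered tertiary C1–H, and the peracid attacks the distal C3a=C4 bond axially, syn to the angular methyl group as in the 6β-hydroxylation of steroidal dienol ethers, giving 4S.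

Step 15
Reactants: 22 (2E)-2-methylbut-2-enoic acid (tiglic acid)
Product: 23 (2R)-2-methylbutanoic acid
Conditions: H2 (4 atm), Ru(OAc)2[(R)-H8-BINAP] (0.5 mol%; H8-BINAP = 2,2'-bis(diphenylphosphino)-5,5',6,6',7,7',8,8'-octahydro-1,1'-binaphthyl), MeOH, rt
Reagents that add atoms: none
Why: Carboxylate-directed asymmetric hydrogenation of the α,β-unsaturated acid with the R ligand sets the 2R centre (the later C6 of the acyl chain) in high ee.

Step 16
Reactants: 23 (2R)-2-methylbutanoic acid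
Product: 24 (2R)-2-methylbutan-1-ol
Conditions: LiAlH4, Et2O, 0 °C → rt; then H2O
Reagents that add atoms: none
Why: Hydride reduction of the acid proceeds through the carboxylate and alkoxide, which are not enolised, so the α-stereocentre is kept.

Step 17
Reactants: 24 (2R)-2-methylbutan-1-ol
Product: 26 (2E,4R)-2,4-dimethylhex-2-enal, via (2R)-2-methylbutanal 25 (not isolated)
Conditions: 2,2,6,6-tetramethylpiperidin-1-oxyl (TEMPO, 10 mol%), PhI(OAc)2 (1.1 equiv), CH2Cl2, rt; then Ph3P=C(CH3)CHO, toluene, 80 °C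
Reagents that add atoms: 2-(triphenyl-λ5-phosphanylidene)propanal, CC(C=O)=P(c1ccccc1)(c1ccccc1)c1ccccc1
Why: Oxoammonium oxidation gives the configurationally labile aldehyde, which is trapped in the same flask by a Wittig reaction with the stabilised ylide to give the (E)-trisubstituted enal without base and without isolation, so 4R is retained.

Step 18
Reactants: 26 (2E,4R)-2,4-dimethylhex-2-enal
Product: 27 ethyl (2E,4E,6R)-4,6-dimethylocta-2,4-dienoate
Conditions: Ph3P=CHCO2Et, toluene, 80 °C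
Reagents that add atoms: ethyl (triphenyl-λ5-phosphanylidene)acetate, CCOC(=O)C=P(c1ccccc1)(c1ccccc1)c1ccccc1
Why: The Wittig reaction of a stabilised ylide with the enal gives the (2E)-enoate under thermodynamic control of oxaphosphetane formation.

Step 19
Reactants: 27 ethyl (2E,4E,6R)-4,6-dimethylocta-2,4-dienoate
Product: 28 (2E,4E,6R)-4,6-dimethylocta-2,4-dienoic acid
Conditions: LiOH, THF/MeOH/H2O, rt; then 1 M HCl
Reagents that add atoms: lithium hydroxide, [Li+].[OH-] (the hydroxyl oxygen)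
Why: Saponification by acyl–oxygen cleavage leaves the diene geometry and the remote stereocentre unchanged.

Step 20
Reactants: 21 tert-butyl (1R,4S,7R,7aS)-1-[2-({[tert-butyl(dimethyl)silyl]oxy}methyl)prop-2-en-1-yl]-4-hydroxy-7a-methyl-2-oxo-2,4,5,6,7,7a-hexahydro-1H-indene-7-carboxylate; 28 (2E,4E,6R)-4,6-dimethylocta-2,4-dienoic acid
Product: 30 tert-butyl (1R,4S,7R,7aS)-1-[2-({[tert-butyl(dimethyl)silyl]oxy}methyl)prop-2-en-1-yl]-4-{[(2E,4E,6R)-4,6-dimethylocta-2,4-dienoyl]oxy}-7a-methyl-2-oxo-2,4,5,6,7,7a-hexahydro-1H-indene-7-carboxylate, via mixed anhydride 29 (not isolated)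
Conditions: 28 (1.5 equiv), 2,4,6-Cl3C6H2COCl, Et3N, THF, rt; then 21, 4-(dimethylamino)pyridine, toluene, rt → 40 °C
Reagents that add atoms: 2,4,6-trichlorobenzoyl chloride, O=C(Cl)c1c(Cl)cc(Cl)cc1Cl (aroyl group held only in 29)
Why: In the Yamaguchi esterification the pyridine catalyst attacks the less hindered dienoyl carbonyl of the mixed anhydride and the acylpyridinium ion acylates the hindered axial alcohol at oxygen, so C4 keeps its configuration.

Step 21
Reactants: 30 tert-butyl (1R,4S,7R,7aS)-1-[2-({[tert-butyl(dimethyl)silyl]oxy}methyl)prop-2-en-1-yl]-4-{[(2E,4E,6R)-4,6-dimethylocta-2,4-dienoyl]oxy}-7a-methyl-2-oxo-2,4,5,6,7,7a-hexahydro-1H-indene-7-carboxylate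
Product: 31 tert-butyl (1R,4S,7R,7aS)-4-{[(2E,4E,6R)-4,6-dimethylocta-2,4-dienoyl]oxy}-1-[2-(hydroxymethyl)prop-2-en-1-yl]-7a-methyl-2-oxo-2,4,5,6,7,7a-hexahydro-1H-indene-7-carboxylate
Conditions: HF·pyridine, pyridine, THF, 0 °C → rt
Reagents that add atoms: none
Why: Buffered fluoride desilylation removes the primary silyl ether without touching either ester or the enone.

Step 22
Reactants: 31 tert-butyl (1R,4S,7R,7aS)-4-{[(2E,4E,6R)-4,6-dimethylocta-2,4-dienoyl]oxy}-1-[2-(hydroxymethyl)prop-2-en-1-yl]-7a-methyl-2-oxo-2,4,5,6,7,7a-hexahydro-1H-indene-7-carboxylate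
Product: 32 tert-butyl (1R,4S,7R,7aS)-4-{[(2E,4E,6R)-4,6-dimethylocta-2,4-dienoyl]oxy}-1-(2-formylprop-2-en-1-yl)-7a-methyl-2-oxo-2,4,5,6,7,7a-hexahydro-1H-indene-7-carboxylate
Conditions: Dess–Martin periodinane (1.3 equiv), CH2Cl2, 0 °C → rt
Reagents that add atoms: none
Why: Dess–Martin oxidation of the primary allylic alcohol gives the 2-substituted acrolein without over-oxidation or alkene migration.

Step 23
Reactants: 32 tert-butyl (1R,4S,7R,7aS)-4-{[(2E,4E,6R)-4,6-dimethylocta-2,4-dienoyl]oxy}-1-(2-formylprop-2-en-1-yl)-7a-methyl-2-oxo-2,4,5,6,7,7a-hexahydro-1H-indene-7-carboxylate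
Product: 33 (1R,4S,7R,7aS)-4-{[(2E,4E,6R)-4,6-dimethylocta-2,4-dienoyl]oxy}-1-(2-formylprop-2-en-1-yl)-7a-methyl-2-oxo-2,4,5,6,7,7a-hexahydro-1H-indene-7-carboxylic acid (target)
Conditions: CF3CO2H/CH2Cl2 (1:4), 0 °C → rt
Reagents that add atoms: none
Why: Acidolysis of the tert-butyl ester by alkyl–oxygen cleavage (loss of isobutene) frees the acid, while the electron-poor enal, the enone and the dienoate are inert to acid and no stereocentre is touched.

## Compound list

1 | (2E)-but-2-enal | C/C=C/C=O | starting material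
2 | [(1E)-buta-1,3-dien-1-yloxy]tri(propan-2-yl)silane | C=C/C=C/O[Si](C(C)C)(C(C)C)C(C)C | intermediate
3 | 3-methylbut-2-enoic acid | CC(C)=CC(=O)O | starting material
4 | tert-butyl 3-methylbut-2-enoate | CC(C)=CC(=O)OC(C)(C)C | intermediate
5 | tert-butyl (2E)-3-methyl-4-oxobut-2-enoate | O=C/C(C)=C/C(=O)OC(C)(C)C | intermediate
6 | tert-butyl (1R,5R,6S)-6-formyl-6-methyl-5-[(triisopropylsilyl)oxy]cyclohex-3-ene-1-carboxylate | O=C[C@]1(C)[C@H](O[Si](C(C)C)(C(C)C)C(C)C)C=CC[C@H]1C(=O)OC(C)(C)C | intermediate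
7 | tert-butyl (1R,2S,3R)-2-formyl-2-methyl-3-[(triisopropylsilyl)oxy]cyclohexane-1-carboxylate | O=C[C@]1(C)[C@H](O[Si](C(C)C)(C(C)C)C(C)C)CCC[C@H]1C(=O)OC(C)(C)C | intermediate
8 | tert-butyl (1R,2S,3R)-2-methyl-2-[(1Z)-prop-1-en-1-yl]-3-[(triisopropylsilyl)oxy]cyclohexane-1-carboxylate | C/C=C\[C@]1(C)[C@H](O[Si](C(C)C)(C(C)C)C(C)C)CCC[C@H]1C(=O)OC(C)(C)C | intermediate
9 | tert-butyl (1R,2S,3R)-2-[2-(9-borabicyclo[3.3.1]nonan-9-yl)propyl]-2-methyl-3-[(triisopropylsilyl)oxy]cyclohexane-1-carboxylate (both epimers at the boron-bearing carbon) | CC(B1C2CCCC1CCC2)C[C@]1(C)[C@H](O[Si](C(C)C)(C(C)C)C(C)C)CCC[C@H]1C(=O)OC(C)(C)C | intermediate (not isolated)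
10 | tert-butyl (1R,2S,3R)-2-(2-hydroxypropyl)-2-methyl-3-[(triisopropylsilyl)oxy]cyclohexane-1-carboxylate (both carbinol epimers) | CC(O)C[C@]1(C)[C@H](O[Si](C(C)C)(C(C)C)C(C)C)CCC[C@H]1C(=O)OC(C)(C)C | intermediate
11 | tert-butyl (1R,2S,3R)-3-hydroxy-2-(2-hydroxypropyl)-2-methylcyclohexane-1-carboxylate (both side-chain carbinol epimers) | CC(O)C[C@]1(C)[C@H](O)CCC[C@H]1C(=O)OC(C)(C)C | intermediate
12 | tert-butyl (1R,2S)-2-methyl-3-oxo-2-(2-oxopropyl)cyclohexane-1-carboxylate | CC(=O)C[C@]1(C)C(=O)CCC[C@H]1C(=O)OC(C)(C)C | intermediate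
13 | tert-butyl (7R,7aS)-3a-hydroxy-7a-methyl-2-oxooctahydro-1H-indene-7-carboxylate (configuration at C3a not defined, lost on dehydration) | C1C(=O)CC2(O)CCC[C@@H](C(=O)OC(C)(C)C)[C@@]21C | intermediate (not isolated)
14 | tert-butyl (7R,7aS)-7a-methyl-2-oxo-2,4,5,6,7,7a-hexahydro-1H-indene-7-carboxylate | C1C(=O)C=C2CCC[C@@H](C(=O)OC(C)(C)C)[C@@]21C | intermediate
15 | 2-methylidenepropane-1,3-diol | C=C(CO)CO | starting material
16 | 2-({[tert-butyl(dimethyl)silyl]oxy}methyl)prop-2-en-1-ol | C=C(CO)CO[Si](C)(C)C(C)(C)C | intermediate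
17 | {[2-(bromomethyl)prop-2-en-1-yl]oxy}(tert-butyl)dimethylsilane | C=C(CBr)CO[Si](C)(C)C(C)(C)C | intermediate
18 | lithium (7R,7aS)-7-(tert-butoxycarbonyl)-7a-methyl-5,6,7,7a-tetrahydro-4H-inden-2-olate | C1=C([O-])C=C2CCC[C@@H](C(=O)OC(C)(C)C)[C@@]21C.[Li+] | intermediate (not isolated)
19 | tert-butyl (1R,7R,7aS)-1-[2-({[tert-butyl(dimethyl)silyl]oxy}methyl)prop-2-en-1-yl]-7a-methyl-2-oxo-2,4,5,6,7,7a-hexahydro-1H-indene-7-carboxylate | C=C(CO[Si](C)(C)C(C)(C)C)C[C@H]1C(=O)C=C2CCC[C@@H](C(=O)OC(C)(C)C)[C@@]21C | intermediate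
20 | tert-butyl (1R,7R,7aS)-1-[2-({[tert-butyl(dimethyl)silyl]oxy}methyl)prop-2-en-1-yl]-7a-methyl-2-[(trimethylsilyl)oxy]-5,6,7,7a-tetrahydro-1H-indene-7-carboxylate | C=C(CO[Si](C)(C)C(C)(C)C)C[C@H]1C(O[Si](C)(C)C)=CC2=CCC[C@@H](C(=O)OC(C)(C)C)[C@@]21C | intermediate (not isolated)
21 | tert-butyl (1R,4S,7R,7aS)-1-[2-({[tert-butyl(dimethyl)silyl]oxy}methyl)prop-2-en-1-yl]-4-hydroxy-7a-methyl-2-oxo-2,4,5,6,7,7a-hexahydro-1H-indene-7-carboxylate | C=C(CO[Si](C)(C)C(C)(C)C)C[C@H]1C(=O)C=C2[C@@H](O)CC[C@@H](C(=O)OC(C)(C)C)[C@@]21C | intermediate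
22 | (2E)-2-methylbut-2-enoic acid | C/C=C(\C)C(=O)O | starting material
23 | (2R)-2-methylbutanoic acid | CC[C@@H](C)C(=O)O | intermediate
24 | (2R)-2-methylbutan-1-ol | CC[C@@H](C)CO | intermediate
25 | (2R)-2-methylbutanal | CC[C@@H](C)C=O | intermediate (not isolated)
26 | (2E,4R)-2,4-dimethylhex-2-enal | CC[C@@H](C)/C=C(\C)C=O | intermediate
27 | ethyl (2E,4E,6R)-4,6-dimethylocta-2,4-dienoate | CC[C@@H](C)/C=C(C)/C=C/C(=O)OCC | intermediate
28 | (2E,4E,6R)-4,6-dimethylocta-2,4-dienoic acid | CC[C@@H](C)/C=C(C)/C=C/C(=O)O | intermediate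
29 | (2E,4E,6R)-4,6-dimethylocta-2,4-dienoic 2,4,6-trichlorobenzoic anhydride | CC[C@@H](C)/C=C(C)/C=C/C(=O)OC(=O)c1c(Cl)cc(Cl)cc1Cl | intermediate (not isolated)
30 | tert-butyl (1R,4S,7R,7aS)-1-[2-({[tert-butyl(dimethyl)silyl]oxy}methyl)prop-2-en-1-yl]-4-{[(2E,4E,6R)-4,6-dimethylocta-2,4-dienoyl]oxy}-7a-methyl-2-oxo-2,4,5,6,7,7a-hexahydro-1H-indene-7-carboxylate | C=C(CO[Si](C)(C)C(C)(C)C)C[C@H]1C(=O)C=C2[C@@H](OC(=O)/C=C/C(C)=C/[C@H](C)CC)CC[C@@H](C(=O)OC(C)(C)C)[C@@]21C | intermediate
31 | tert-butyl (1R,4S,7R,7aS)-4-{[(2E,4E,6R)-4,6-dimethylocta-2,4-dienoyl]oxy}-1-[2-(hydroxymethyl)prop-2-en-1-yl]-7a-methyl-2-oxo-2,4,5,6,7,7a-hexahydro-1H-indene-7-carboxylate | C=C(CO)C[C@H]1C(=O)C=C2[C@@H](OC(=O)/C=C/C(C)=C/[C@H](C)CC)CC[C@@H](C(=O)OC(C)(C)C)[C@@]21C | intermediate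
32 | tert-butyl (1R,4S,7R,7aS)-4-{[(2E,4E,6R)-4,6-dimethylocta-2,4-dienoyl]oxy}-1-(2-formylprop-2-en-1-yl)-7a-methyl-2-oxo-2,4,5,6,7,7a-hexahydro-1H-indene-7-carboxylate | C=C(C=O)C[C@H]1C(=O)C=C2[C@@H](OC(=O)/C=C/C(C)=C/[C@H](C)CC)CC[C@@H](C(=O)OC(C)(C)C)[C@@]21C | intermediate
33 | (1R,4S,7R,7aS)-4-{[(2E,4E,6R)-4,6-dimethylocta-2,4-dienoyl]oxy}-1-(2-formylprop-2-en-1-yl)-7a-methyl-2-oxo-2,4,5,6,7,7a-hexahydro-1H-indene-7-carboxylic acid | C=C(C=O)C[C@H]1C(=O)C=C2[C@@H](OC(=O)/C=C/C(C)=C/[C@H](C)CC)CC[C@@H](C(=O)O)[C@@]21C | target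

## Step count and risks

Total step count: 23.
Longest linear sequence: 15 steps (3 → 4 → 5 → 6 → 7 → 8 → 10 → 11 → 12 → 14 → 19 → 21 → 30 → 31 → 32 → 33; steps 2–10, 13, 14, 20–23).

Steps most likely to fail:

Step 4 (asymmetric Diels–Alder). The cationic boron catalyst may degrade the silyl dienol ether or give insufficient ee with the β-ester-substituted enal. The fallback moves absolute control from the catalyst to a removable auxiliary on the diene. It sets out from 1: the potassium dienolate of crotonaldehyde (KOtBu, THF, −78 °C) is O-acylated with (2S)-2-methoxy-2-phenylacetyl chloride to give (1E)-buta-1,3-dien-1-yl (2S)-2-methoxy-2-phenylacetate F1. A BF3·OEt2-promoted cycloaddition of F1 with 5 (CH2Cl2, −78 °C) gives tert-butyl (1R,5R,6S)-6-formyl-5-{[(2S)-2-methoxy-2-phenylacetyl]oxy}-6-methylcyclohex-3-ene-1-carboxylate F2, purified from its diastereomer by chromatography (the mirror-image auxiliary is used if this one shields the wrong diene face). K2CO3 in MeOH at 0 °C removes the activated α-alkoxy ester to give tert-butyl (1R,5R,6S)-6-formyl-5-hydroxy-6-methylcyclohex-3-ene-1-carboxylate F3, and iPr3SiOTf with 2,6-lutidine brings the route back at 6.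

Step 13 (configuration at C1). The facial preference of the alkylation next to the quaternary carbon is argued from sterics and is not proven. The fallback sets the centre by protonation instead of by C–C bond formation. It sets out from 14: if alkylation gives mainly the C1 epimer tert-butyl (1S,7R,7aS)-1-[2-({[tert-butyl(dimethyl)silyl]oxy}methyl)prop-2-en-1-yl]-7a-methyl-2-oxo-2,4,5,6,7,7a-hexahydro-1H-indene-7-carboxylate F4, this is deprotonated again (LiN(iPr)2, THF, −78 °C) to lithium (7R,7aS)-7-(tert-butoxycarbonyl)-1-[2-({[tert-butyl(dimethyl)silyl]oxy}methyl)prop-2-en-1-yl]-7a-methyl-5,6,7,7a-tetrahydro-4H-inden-2-olate F5. Quenching with 2,6-di-tert-butylphenol delivers the proton from the face the electrophile had used, which pushes the side chain syn to the methyl group and returns to the route at 19.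

Step 14 (vinylogous Rubottom oxidation). Enolisation may compete at C1, and the peracid may enter anti to the angular methyl group. The fallback changes the fragment union from acylation with retention to esterification with inversion. It sets out from 19: if the equatorial epimer tert-butyl (1R,4R,7R,7aS)-1-[2-({[tert-butyl(dimethyl)silyl]oxy}methyl)prop-2-en-1-yl]-4-hydroxy-7a-methyl-2-oxo-2,4,5,6,7,7a-hexahydro-1H-indene-7-carboxylate F6 is obtained, it is coupled with acid 28 under Mitsunobu conditions (PPh3, diisopropyl azodicarboxylate, toluene, 0 °C → rt). Inversion at C4 gives ester 30 directly, where the route is rejoined.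

## Further compounds

F1 | step 4 | (1E)-buta-1,3-dien-1-yl (2S)-2-methoxy-2-phenylacetate | C=C/C=C/OC(=O)[C@@H](OC)c1ccccc1
F2 | step 4 | tert-butyl (1R,5R,6S)-6-formyl-5-{[(2S)-2-methoxy-2-phenylacetyl]oxy}-6-methylcyclohex-3-ene-1-carboxylate | O=C[C@]1(C)[C@H](OC(=O)[C@@H](OC)c2ccccc2)C=CC[C@H]1C(=O)OC(C)(C)C
F3 | step 4 | tert-butyl (1R,5R,6S)-6-formyl-5-hydroxy-6-methylcyclohex-3-ene-1-carboxylate | O=C[C@]1(C)[C@H](O)C=CC[C@H]1C(=O)OC(C)(C)C
F4 | step 13 | tert-butyl (1S,7R,7aS)-1-[2-({[tert-butyl(dimethyl)silyl]oxy}methyl)prop-2-en-1-yl]-7a-methyl-2-oxo-2,4,5,6,7,7a-hexahydro-1H-indene-7-carboxylate | C=C(CO[Si](C)(C)C(C)(C)C)C[C@@H]1C(=O)C=C2CCC[C@@H](C(=O)OC(C)(C)C)[C@@]21C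
F5 | step 13 | lithium (7R,7aS)-7-(tert-butoxycarbonyl)-1-[2-({[tert-butyl(dimethyl)silyl]oxy}methyl)prop-2-en-1-yl]-7a-methyl-5,6,7,7a-tetrahydro-4H-inden-2-olate | C=C(CO[Si](C)(C)C(C)(C)C)CC1=C([O-])C=C2CCC[C@@H](C(=O)OC(C)(C)C)[C@@]21C.[Li+]
F6 | step 14 | tert-butyl (1R,4R,7R,7aS)-1-[2-({[tert-butyl(dimethyl)silyl]oxy}methyl)prop-2-en-1-yl]-4-hydroxy-7a-methyl-2-oxo-2,4,5,6,7,7a-hexahydro-1H-indene-7-carboxylate | C=C(CO[Si](C)(C)C(C)(C)C)C[C@H]1C(=O)C=C2[C@H](O)CC[C@@H](C(=O)OC(C)(C)C)[C@@]21C
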